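**Retrosynthetic overview**
1. Ester C–O bond: protecting-group-free Mitsunobu coupling of 2,3-dihydroxybenzoic acid with (S)-14-methylhexadecan-1-ol.
2. C14 stereocentre: not taken from the chiral pool (the usual (S)-2-methylbutyl Grignard coupling). It is created by Zr-catalysed asymmetric ethylalumination (Negishi ZACA) of a terminal alkene, then protonolysis: CH=CH2 becomes CH(Et)CH3.
3. The ZACA substrate, pentadec-14-en-1-ol, comes from a Cu-catalysed sp3–sp3 coupling of 11-bromoundecan-1-ol with but-3-enylmagnesium bromide.
4. No ring is formed; the only ring (the catechol arene) is bought as 2,3-dihydroxybenzoic acid.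

Assumption: the target stereocentre is (S) (anteiso chain, (S)-14-methylhexadecyl ester), and both enantiomers of bis(1-neomenthylindenyl)zirconium dichloride, (NMI)2ZrCl2, are purchasable.

**Step 1**
Reactants: 1, 11-bromoundecan-1-ol; 2, but-3-enylmagnesium bromide (0.5 M in THF, 2.5 equiv)
Product: 3, pentadec-14-en-1-ol, CH2=CH(CH2)13OH
Conditions: Li2CuCl4 (5 mol %), THF, −78 °C → rt, 12 h; sat. NH4Cl
Reagents that add atoms: but-3-enylmagnesium bromide, C=CCC[Mg]Br
Why: Kochi-type Cu-catalysed Grignard/primary alkyl bromide cross-coupling; the first equivalent of Grignard only deprotonates the OH (the magnesium alkoxide is inert), the terminal alkene is untouched, and no stereocentre is involved.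

**Step 2**
Reactants: 3, pentadec-14-en-1-ol; 4, triethylaluminium (3.0 equiv; the first equivalent converts OH to OAlEt2)
Product: 5, (S)-14-methylhexadecan-1-ol
Conditions: Et3Al, (+)-(NMI)2ZrCl2 (5 mol %), CH2Cl2, 0 → 23 °C, 24 h, strict Ar; then 2 M HCl, 0 °C
Reagents that add atoms: triethylaluminium, CC[Al](CC)CC (one ethyl group is retained; the C–Al bond becomes C–H on acid quench)
Why: Negishi ZACA (Zr-catalysed asymmetric carboalumination, acyclic pathway in chlorinated solvent). Et is delivered to the internal alkene carbon (C14) on the face selected by the chiral zirconocene, and Al goes to the terminal carbon; protonolysis turns CH2–Al into the methyl branch, so the Me/Et/alkyl stereocentre is set in one operation. Free ω-alkenols are known substrates as their in situ aluminium alkoxides, and ethylalumination typically gives 90–95% ee. The (−)-catalyst gives the (R)-2-alkylalkan-1-ol series from 1-alkenes, which corresponds to (R) here, so the (+)-catalyst is used for (S); this sense is assigned by analogy and must be confirmed on the product.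

**Step 3**
Reactants: 5, (S)-14-methylhexadecan-1-ol; 6, 2,3-dihydroxybenzoic acid (1.3 equiv)
Product: 7, Gentiside C, (S)-14-methylhexadecyl 2,3-dihydroxybenzoate
Conditions: PPh3 (1.2 equiv), DIAD (1.2 equiv, added last, dropwise), THF, 0 °C → rt
Reagents that add atoms: none beyond reactant 6 (OC(=O)c1cccc(O)c1O); PPh3 and DIAD contribute no atoms, and the alcohol oxygen leaves as Ph3P=O
Why: Chemoselective Mitsunobu esterification of a phenolic acid. The carboxylic acid (pKa about 3) protonates the betaine and its carboxylate displaces the primary alkoxyphosphonium far faster than the phenols (pKa about 10) can, so the catechol needs no protection. The stereocentre is 13 carbons from the reacting centre and is untouched.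

**Compound list**
1 | 11-bromoundecan-1-ol | OCCCCCCCCCCCBr | starting material
2 | but-3-enylmagnesium bromide | C=CCC[Mg]Br | starting material
3 | pentadec-14-en-1-ol | C=CCCCCCCCCCCCCCO | intermediate
4 | triethylaluminium | CC[Al](CC)CC | starting material (reagent)
5 | (S)-14-methylhexadecan-1-ol | CC[C@H](C)CCCCCCCCCCCCCO | intermediate
6 | 2,3-dihydroxybenzoic acid | OC(=O)c1cccc(O)c1O | starting material
7 | Gentiside C, (S)-14-methylhexadecyl 2,3-dihydroxybenzoate | CC[C@H](C)CCCCCCCCCCCCCOC(=O)c1cccc(O)c1O | target

**Total step count:** 3
**Longest linear sequence:** 3 steps (1 → 3 → 5 → 7)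

**Steps most likely to fail, with fallbacks**
1. Step 2 (ZACA ethylalumination/protonolysis). The ee ceiling is about 90–95%, so the product is enantioenriched rather than strictly enantiopure, and the remote methyl centre cannot be upgraded by crystallisation. Competing hydroalumination gives pentadecan-1-ol, which is hard to separate from 5, and the sense of induction must be verified. Fallback: abandon catalytic induction and make 5 in one step from the chiral pool, by Li2CuCl4-catalysed coupling of (S)-2-methylbutylmagnesium bromide (from (S)-1-bromo-2-methylbutane, >99% ee) with 12-bromododecan-1-ol.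
2. Step 3 (Mitsunobu with the free catechol acid). Risks are phenol O-alkylation, catechol–phosphorane formation, and difficult removal of Ph3P=O and the hydrazide. Fallback: switch to acyl activation of a protected acid: 2,3-bis(benzyloxy)benzoic acid with 5 under EDC/DMAP in CH2Cl2, then H2, Pd/C in EtOAc to remove both benzyl groups (the molecule has no other reducible group).
3. Step 1 (Cu-catalysed coupling on the unprotected bromo alcohol). Risks are alkoxide aggregation, Wurtz homocoupling, and unreacted 1 co-eluting with 3. Fallback: reverse the polarity and disconnect at C4–C5 instead: undec-10-enylmagnesium bromide (from 11-bromoundec-1-ene) with 2-(4-bromobutoxy)tetrahydropyran under Li2CuCl4, then PPTS/MeOH to release 3.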